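A first reading taken on the plateau gives only a floor for a rate. The autumn run is such a case: 62.9% at 90.0 min stands level with 62.5% at 360 min.

in all of them: substrate 0.40 M

| charge | partner | free catalyst | temperature | remark | time |
|---|---|---|---|---|---|
| summer | 0.80 M | 0.18 mM | 35 °C | run made earlier |  |
| autumn | 0.80 M | 0.27 mM | 85 °C | run made earlier |  |
| spring | 0.40 M | 0.36 mM | 35 °C | run made earlier |  |
| delta | 0.800 M | 0.36 mM | 130 °C |  | 40 min |
| zeta | 0.800 M | 0.36 mM | 100 °C |  | 40 min |
| epsilon | 0.800 M | 0.36 mM | 40 °C |  | 40 min |
| theta | 0.800 M | 0.36 mM | 70 °C |  | 40 min |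

- summer (time / min: target / %): 600: 32.6; 1800: 77.7; 3000: 86.7; 4320: 86.0
- autumn (time / min: target / %): 90.0: 62.9; 180: 64.6; 300: 62.4; 360: 62.5
- spring (time / min: target / %): 360: 35.8; 900: 70.2; 1800: 73.5; 4320: 72.5

(each reading ± 1 percentage point)

- the best flask by amount of target, in percent of the substrate charged; "all alike" if 1.5 percentage points covers them all (delta / zeta / epsilon / theta / all alike)
- amount of target at the end, in percent of the substrate charged, delta
- amount of target at the end, in percent of the substrate charged, zeta
- amount of target at the end, in percent of the substrate charged, epsilon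
- amount of target at the end, in percent of the substrate charged, theta

The reckoning here is my own, and it goes to epsilon, the coldest flask. Target formed, over catalyst charged and time, is read from the first readings at 35 °C:

summer: 1.21 min⁻¹
spring: 1.10 min⁻¹

The summer value is the turnover rate: target made per catalyst per minute. Spring holds half the partner and twice the catalyst of summer, and the two readings stand close. So target is reckoned as turnover × catalyst × time.

Epsilon at that turnover: 4.35%

That number is the large thing, and the step from 35 °C to 40 °C is the correction. This is the weak link, so it is reforged from the autumn run: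

autumn turnover, a floor: 10.4 min⁻¹
gain over the whole span, a floor: 8.58
share of that span in epsilon's step: 0.100
correction, span raised to that share: 1.24
epsilon, leaning low: 5.39%

The forecast names zeta as best. It gives delta 42% (34% to 49%), zeta 54% (47% to 59%), epsilon 6% (4% to 10%) and theta 48% (28% to 69%). Its epsilon stands above my estimate. Its verdict: “Zeta probably wins, narrowly over theta.”

The best flask is theta, with delta at 39.3%, zeta at 60.1%, epsilon at 7.56% and theta at 71.0%.

    partner → decomposed reagent (k = 5.00 × 10⁻⁴ s⁻¹, Ea = 93.0 kJ mol⁻¹)
    catalyst intermediate A → by-product + catalyst intermediate B (k = 19.0 s⁻¹, Ea = 77.0 kJ mol⁻¹)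
    2 partner → homo dimer (k = 5.60 × 10⁻⁵ M⁻¹ s⁻¹, Ea = 99.0 kJ mol⁻¹)
    catalyst intermediate C → free catalyst + target (k = 1.20 s⁻¹, Ea = 93.0 kJ mol⁻¹)
    substrate + catalyst intermediate B ⇌ catalyst intermediate C (K = 5.30 M⁻¹, k = 3.40 M⁻¹ s⁻¹, Ea = 58.0 kJ mol⁻¹, ΔH = −39.0 kJ mol⁻¹)
    partner + free catalyst ⇌ catalyst intermediate A (K = 2.00 M⁻¹, k = 45.0 M⁻¹ s⁻¹, Ea = 59.0 kJ mol⁻¹, ΔH = 17.0 kJ mol⁻¹)
    (constants at 70 °C)

Delta has stopped with partner at 0%, and ten times the time changes nothing. The step from partner to decomposed reagent is the main reason, for delta without it reaches 100%. Epsilon is still turning over: catalyst intermediate C, its resting state, holds 65.5% of the catalyst. Epsilon's turnover reads 2.10 min⁻¹, which is 1.74 times the summer value and above the corrected figure. For a neighbour flask, like epsilon but with 0.610 mM of free catalyst, this gives 12.8%; the flask computes 12.7%.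

(The earlier runs and the new flask stem from a simulated flask with made-up constants, noise included.)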